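**Retrosynthetic overview**
1. Feature: ring A reads C1'(acyl)-C2'(OH)-C3'(prenyl)-C4'(OH)-C5'(H)-C6'(H). C2' to C5', with both oxygens and the prenyl group, are the four diene carbons of the bis-silylated dienol of methyl 2-prenylacetoacetate. C1' and C6' are the two sp carbons of an ethynyl styryl ketone.
2. Key disconnection: C1'-C2' and C5'-C6', by [4+2] cycloaddition and aromatisation (loss of methanol and of the trimethylsilyl groups) on the intact (E)-enone. No resorcinol has to be C-prenylated between its hydroxyl groups.
3. Enynone: the C(=O)-C(sp) bond comes from a Weinreb amide and ethynylmagnesium bromide, and the C5-vinyl bond from a Heck reaction of a 5-bromo-2,3-dihydrobenzofuran.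
4. Dihydrofuran ring: O1-C2 by 5-exo phenoxide opening (inversion) of a threo epoxy alcohol. C3 is fixed by Sharpless kinetic resolution of the aryl alkenyl carbinol and C2 by hydroxyl-directed epoxidation.
5. Order of rings: ring B is bought (5-bromosalicylaldehyde), the dihydrofuran ring is closed in step 5, and ring A is built last in step 12.

Key step: step 12

Assumption: the SMILES is read as (2R,3R) in the dihydrobenzofuran, which places 3-OH and the 2-(2-hydroxypropan-2-yl) group trans; the route is built for this isomer.

**Route**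

Step 1
Reactants: 1 5-bromosalicylaldehyde
Product: 2 5-bromo-2-(triisopropylsilyloxy)benzaldehyde
Conditions: TIPSCl, imidazole, DMF, rt
Reagents that add atoms: chlorotriisopropylsilane, CC(C)[Si](Cl)(C(C)C)C(C)C
Why: Imidazole-promoted silylation of a phenol; the bulky TIPS ether masks the phenol (which, if free, would turn the later allylic alcohol into a 2,2-dimethylchromene through an ortho-quinone methide), resists O-to-O migration in step 2 and can later be removed by fluoride without acid.

Step 2
Reactants: 2 5-bromo-2-(triisopropylsilyloxy)benzaldehyde; 3 2-methylprop-1-enylmagnesium bromide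
Product: 4 rac-1-[5-bromo-2-(triisopropylsilyloxy)phenyl]-3-methylbut-2-en-1-ol
Conditions: THF, -78 to -20 °C; then H2O
Reagents that add atoms: none
Why: 1,2-Addition of an alkenyl Grignard reagent to an aromatic aldehyde brings in C2 and the C(CH3)2 carbons and turns the aldehyde carbon into C3; the aryl bromide does not exchange at this temperature, and the carbinol centre is formed racemic.

Step 3
Reactants: 4 rac-1-[5-bromo-2-(triisopropylsilyloxy)phenyl]-3-methylbut-2-en-1-ol
Product: 5 (S)-1-[5-bromo-2-(triisopropylsilyloxy)phenyl]-3-methylbut-2-en-1-ol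
Conditions: Ti(OiPr)4 (0.2 equiv), L-(+)-DIPT (0.3 equiv), t-BuOOH (0.6 equiv), 4 Å MS, CH2Cl2, -20 °C, stopped beyond half conversion
Reagents that add atoms: none
Why: Sharpless kinetic resolution; with L-(+)-DIPT the enantiomer spatially related to the fast-reacting (S)-alkyl alkenyl carbinols (here R, because aryl outranks alkenyl) is epoxidised faster, so the (S)-alcohol (future C3) should be left in high enantiomeric purity, and this firm empirical rule is preferred to an enone reduction, where an aryl and an alkenyl flank offer no dependable facial bias.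

Step 4
Reactants: 5 (S)-1-[5-bromo-2-(triisopropylsilyloxy)phenyl]-3-methylbut-2-en-1-ol
Product: 6 (R)-[5-bromo-2-(triisopropylsilyloxy)phenyl][(2S)-3,3-dimethyloxiran-2-yl]methanol (threo)
Conditions: mCPBA, NaHCO3 (buffer), CH2Cl2, 0 °C
Reagents that add atoms: 3-chloroperoxybenzoic acid, O=C(OO)c1cccc(Cl)c1
Why: Hydroxyl-directed peracid epoxidation (Henbest effect); A(1,3) strain with the cis-methyl group holds the carbinol C-H in the alkene plane, so the hydrogen-bonded peracid attacks the face that carries OH and should give the threo epoxy alcohol with an (S)-oxirane carbon, the carbinol descriptor changing from S to R only because the priorities change.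

Step 5
Reactants: 6 (R)-[5-bromo-2-(triisopropylsilyloxy)phenyl][(2S)-3,3-dimethyloxiran-2-yl]methanol
Product: 8 (2R,3R)-5-bromo-2-(2-hydroxypropan-2-yl)-2,3-dihydro-1-benzofuran-3-ol, via tetrabutylammonium phenoxide 7 (not isolated)
Conditions: TBAF, THF, 0 °C to rt; then H2O
Reagents that add atoms: none
Why: Fluoride cleaves the aryl silyl ether and the phenoxide opens the oxirane at its secondary carbon in a base-mediated 5-exo-tet SN2 closure (6-endo attack at the tertiary carbon would need acid), the inversion turning the (S)-oxirane carbon into (2R) and placing C(CH3)2OH trans to the untouched 3-OH.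

Step 6
Reactants: 8 (2R,3R)-5-bromo-2-(2-hydroxypropan-2-yl)-2,3-dihydro-1-benzofuran-3-ol
Product: 9 (2R,3R)-5-bromo-3-(triethylsilyloxy)-2-[2-(triethylsilyloxy)propan-2-yl]-2,3-dihydro-1-benzofuran
Conditions: TESOTf, 2,6-lutidine, CH2Cl2, -78 to 0 °C
Reagents that add atoms: triethylsilyl trifluoromethanesulfonate, CC[Si](CC)(CC)OS(=O)(=O)C(F)(F)F
Why: Silyl triflate and lutidine silylate even the tertiary alcohol; TES is chosen for both oxygens because it removes the acidic protons that would consume Grignard reagent 12 and ketene acetal 20, yet leaves under nearly neutral fluoride, whereas a tertiary TBS ether would need conditions that endanger the benzylic alcohol and the 2'-hydroxychalcone.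

Step 7
Reactants: 9 (2R,3R)-5-bromo-3-(triethylsilyloxy)-2-[2-(triethylsilyloxy)propan-2-yl]-2,3-dihydro-1-benzofuran; 10 N-methoxy-N-methylacrylamide
Product: 11 (E)-N-methoxy-N-methyl-3-{(2R,3R)-3-(triethylsilyloxy)-2-[2-(triethylsilyloxy)propan-2-yl]-2,3-dihydro-1-benzofuran-5-yl}prop-2-enamide
Conditions: Pd(OAc)2 (5 mol %), P(o-tol)3 (12 mol %), Et3N, DMF, 100 °C
Reagents that add atoms: none
Why: Mizoroki-Heck reaction; oxidative addition of the unhindered aryl bromide to zerovalent palladium, syn insertion of the acrylamide at its CH2 terminus and syn beta-hydride elimination should give the (E)-cinnamamide, with the silyl ethers and both stereocentres as remote spectators.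

Step 8
Reactants: 11 (E)-N-methoxy-N-methyl-3-{(2R,3R)-3-(triethylsilyloxy)-2-[2-(triethylsilyloxy)propan-2-yl]-2,3-dihydro-1-benzofuran-5-yl}prop-2-enamide; 12 ethynylmagnesium bromide
Product: 13 (E)-1-{(2R,3R)-3-(triethylsilyloxy)-2-[2-(triethylsilyloxy)propan-2-yl]-2,3-dihydro-1-benzofuran-5-yl}pent-1-en-4-yn-3-one
Conditions: THF, 0 °C; inverse quench into cold 10% aq. citric acid
Reagents that add atoms: none
Why: Weinreb ketone synthesis; the alkynyl Grignard reagent adds 1,2 and the magnesium chelate holds until the quench, so no over-addition occurs, and the cold acidic inverse quench protonates the liberated N,O-dimethylhydroxylamine before it can add to the terminal ynone.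

Step 9
Reactants: 14 methyl acetoacetate; 15 prenyl bromide
Product: 17 methyl 2-acetyl-5-methylhex-4-enoate, via sodium enolate 16 (not isolated)
Conditions: NaH, THF, 0 °C; then 15, 0 °C to rt
Reagents that add atoms: none
Why: Acetoacetic ester alkylation; the stabilised enolate displaces the primary allylic bromide by SN2 at carbon, a slight excess of 14 holds back dialkylation, and the new centre is racemic and is erased in step 10.

Step 10
Reactants: 17 methyl 2-acetyl-5-methylhex-4-enoate
Product: 18 methyl 5-methyl-2-[1-(trimethylsilyloxy)ethylidene]hex-4-enoate (E/Z mixture)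
Conditions: TMSCl, Et3N, toluene, rt
Reagents that add atoms: chlorotrimethylsilane, C[Si](C)(C)Cl
Why: Soft enolisation and O-silylation of a beta-keto ester gives the conjugated silyl enol ether; its geometry and any terminal enol ether isomer do not matter, because all converge on the same dienolate in step 11.

Step 11
Reactants: 18 methyl 5-methyl-2-[1-(trimethylsilyloxy)ethylidene]hex-4-enoate
Product: 20 1-methoxy-2-(3-methylbut-2-enyl)-1,3-bis(trimethylsilyloxy)buta-1,3-diene, via lithium dienolate 19 (not isolated)
Conditions: LiN(iPr)2 (LDA), THF, -78 °C; then TMSCl, -78 °C to rt; used crude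
Reagents that add atoms: chlorotrimethylsilane, C[Si](C)(C)Cl
Why: Kinetic gamma-deprotonation of the vinylogous ester followed by O-silylation of the ester enolate is the standard second stage in making 1-alkoxy-1,3-bis(silyloxy)butadienes, and both ketene acetal geometries lead to the same arene.

Step 12
Reactants: 13 (E)-1-{(2R,3R)-3-(triethylsilyloxy)-2-[2-(triethylsilyloxy)propan-2-yl]-2,3-dihydro-1-benzofuran-5-yl}pent-1-en-4-yn-3-one; 20 1-methoxy-2-(3-methylbut-2-enyl)-1,3-bis(trimethylsilyloxy)buta-1,3-diene
Product: 22 paratocarpin G bis(triethylsilyl) ether, via cyclohexadiene cycloadduct 21 (not isolated)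
Conditions: 20 (2 equiv), toluene, rt to 60 °C; then 5% aq. citric acid, THF, 0 °C
Reagents that add atoms: none
Why: The CH2 terminus of 20, activated by both oxygen donors, bonds to the unsubstituted alkyne carbon of 13 (C5'-C6') and the ketene acetal carbon bonds to the acyl-bearing alkyne carbon (C1'-C2'), either as an asynchronous concerted [4+2] cycloaddition or as a Mukaiyama-Michael addition followed by 6-(enolexo)-exo-trig closure of the allenolate on the carboxonium carbon, giving cyclohexa-1,4-diene 21. Mild acid then cleaves the ketal O-Si bond, the hemiketal expels methanol, the enol silyl ether is hydrolysed and tautomerisation gives the resorcinol ring. The closest known reaction type is the Diels-Alder reaction and aromatisation of 1-alkoxy-1,3-bis(silyloxy)butadienes with acetylenic ketones and esters, which gives 2,4-dihydroxyaryl carbonyl compounds. No lasting stereocentre is made, since the ketal carbon of 21 forms as a mixture and is flattened on aromatisation, while C2, C3 and the (E)-alkene are spectators. Regioselectivity follows from this matched polarity and puts the acyl group ortho to one OH and para to the other, with the prenyl group between the two oxygens. Chemoselectivity for the alkyne over the styryl alkene is secured by the unhindered and more electrophilic sp terminus, whereas the alkene terminus carries an aryl ring whose para oxygen donates into the enone.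

Step 13
Reactants: 22 paratocarpin G bis(triethylsilyl) ether
Product: 23 paratocarpin G
Conditions: Et3N·3HF, THF, rt
Reagents that add atoms: none
Why: Fluoride-driven Si-O cleavage under nearly neutral conditions frees both alcohols without touching a C-O bond, so C2 and C3 keep their configuration, and it avoids both the acid that would ionise the benzylic C3-O bond (loss of water and acetone to a benzofuran) and the base that would close the 2'-hydroxychalcone to a flavanone.

**Compound list**
1 | 5-bromosalicylaldehyde | O=Cc1cc(Br)ccc1O | starting material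
2 | 5-bromo-2-(triisopropylsilyloxy)benzaldehyde | O=Cc1cc(Br)ccc1O[Si](C(C)C)(C(C)C)C(C)C | intermediate
3 | 2-methylprop-1-enylmagnesium bromide | CC(C)=C[Mg]Br | starting material
4 | rac-1-[5-bromo-2-(triisopropylsilyloxy)phenyl]-3-methylbut-2-en-1-ol | CC(C)=CC(O)c1cc(Br)ccc1O[Si](C(C)C)(C(C)C)C(C)C | intermediate
5 | (S)-1-[5-bromo-2-(triisopropylsilyloxy)phenyl]-3-methylbut-2-en-1-ol | CC(C)=C[C@H](O)c1cc(Br)ccc1O[Si](C(C)C)(C(C)C)C(C)C | intermediate
6 | (R)-[5-bromo-2-(triisopropylsilyloxy)phenyl][(2S)-3,3-dimethyloxiran-2-yl]methanol | CC1(C)O[C@H]1[C@H](O)c1cc(Br)ccc1O[Si](C(C)C)(C(C)C)C(C)C | intermediate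
7 | tetrabutylammonium 4-bromo-2-{(R)-[(2S)-3,3-dimethyloxiran-2-yl](hydroxy)methyl}phenoxide | CC1(C)O[C@H]1[C@H](O)c1cc(Br)ccc1[O-].CCCC[N+](CCCC)(CCCC)CCCC | intermediate
8 | (2R,3R)-5-bromo-2-(2-hydroxypropan-2-yl)-2,3-dihydro-1-benzofuran-3-ol | Brc1ccc2c(c1)[C@@H](O)[C@H](C(C)(C)O)O2 | intermediate
9 | (2R,3R)-5-bromo-3-(triethylsilyloxy)-2-[2-(triethylsilyloxy)propan-2-yl]-2,3-dihydro-1-benzofuran | Brc1ccc2c(c1)[C@@H](O[Si](CC)(CC)CC)[C@H](C(C)(C)O[Si](CC)(CC)CC)O2 | intermediate
10 | N-methoxy-N-methylacrylamide | C=CC(=O)N(C)OC | starting material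
11 | (E)-N-methoxy-N-methyl-3-{(2R,3R)-3-(triethylsilyloxy)-2-[2-(triethylsilyloxy)propan-2-yl]-2,3-dihydro-1-benzofuran-5-yl}prop-2-enamide | CON(C)C(=O)/C=C/c1ccc2c(c1)[C@@H](O[Si](CC)(CC)CC)[C@H](C(C)(C)O[Si](CC)(CC)CC)O2 | intermediate
12 | ethynylmagnesium bromide | C#C[Mg]Br | starting material
13 | (E)-1-{(2R,3R)-3-(triethylsilyloxy)-2-[2-(triethylsilyloxy)propan-2-yl]-2,3-dihydro-1-benzofuran-5-yl}pent-1-en-4-yn-3-one | C#CC(=O)/C=C/c1ccc2c(c1)[C@@H](O[Si](CC)(CC)CC)[C@H](C(C)(C)O[Si](CC)(CC)CC)O2 | intermediate
14 | methyl acetoacetate | COC(=O)CC(C)=O | starting material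
15 | prenyl bromide (1-bromo-3-methylbut-2-ene) | CC(C)=CCBr | starting material
16 | sodium enolate of methyl acetoacetate | COC(=O)C=C(C)[O-].[Na+] | intermediate
17 | methyl 2-acetyl-5-methylhex-4-enoate (racemic, labile centre) | COC(=O)C(CC=C(C)C)C(C)=O | intermediate
18 | methyl 5-methyl-2-[1-(trimethylsilyloxy)ethylidene]hex-4-enoate (E/Z mixture) | COC(=O)C(CC=C(C)C)=C(C)O[Si](C)(C)C | intermediate
19 | lithium dienolate of 18 | C=C(O[Si](C)(C)C)C(CC=C(C)C)=C(OC)[O-].[Li+] | intermediate
20 | 1-methoxy-2-(3-methylbut-2-enyl)-1,3-bis(trimethylsilyloxy)buta-1,3-diene (either ketene acetal geometry) | C=C(O[Si](C)(C)C)C(CC=C(C)C)=C(OC)O[Si](C)(C)C | intermediate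
21 | (E)-1-[6-methoxy-5-(3-methylbut-2-enyl)-4,6-bis(trimethylsilyloxy)cyclohexa-1,4-dien-1-yl]-3-{(2R,3R)-3-(triethylsilyloxy)-2-[2-(triethylsilyloxy)propan-2-yl]-2,3-dihydro-1-benzofuran-5-yl}prop-2-en-1-one (both ketal epimers) | COC1(O[Si](C)(C)C)C(CC=C(C)C)=C(O[Si](C)(C)C)CC=C1C(=O)/C=C/c1ccc2c(c1)[C@@H](O[Si](CC)(CC)CC)[C@H](C(C)(C)O[Si](CC)(CC)CC)O2 | intermediate
22 | paratocarpin G bis(triethylsilyl) ether | CC(C)=CCc1c(O)ccc(C(=O)/C=C/c2ccc3c(c2)[C@@H](O[Si](CC)(CC)CC)[C@H](C(C)(C)O[Si](CC)(CC)CC)O3)c1O | intermediate
23 | paratocarpin G | CC(C)=CCc1c(O)ccc(C(=O)/C=C/c2ccc3c(c2)[C@@H](O)[C@H](C(C)(C)O)O3)c1O | target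

**Step count**
Total step count: 13.
Longest linear sequence: 10 steps (steps 1 to 8, 12 and 13).

**Steps most likely to fail**

Step 12 (key step).
- What may go wrong: the diene may be consumed by conjugate addition at the styryl terminus. The addition may stop after the first C-C bond through silyl transfer to the allenolate. The terminal ynone may oligomerise on warming. Aromatisation may proceed by loss of silanol in place of methanol.
- Fallback: it sets out from 20 and 9 and comes back at 22. Diene 20 is combined in the same way with commercial but-3-yn-2-one, a small ynone without a second acceptor. The same mild acid work-up should give 1-[2,4-dihydroxy-3-(3-methylbut-2-enyl)phenyl]ethanone F1. Bromide 9 is converted by bromine-lithium exchange (n-BuLi, THF, -78 °C) and DMF into (2R,3R)-3-(triethylsilyloxy)-2-[2-(triethylsilyloxy)propan-2-yl]-2,3-dihydro-1-benzofuran-5-carbaldehyde F2. A Claisen-Schmidt condensation of the fully deprotonated ketone F1 (LiN(SiMe3)2, THF, -78 °C to rt) with aldehyde F2 then forms the enone C=C bond and gives 22.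

Step 3.
- What may go wrong: the cis-methyl group and the bulky aryl group may crowd the titanium-bound transition state, so that both enantiomers are epoxidised at similar rates. The Lewis acid may also ionise the doubly activated carbinol and erode its configuration.
- Fallback: it sets out from 2 and 3 and comes back at 5, replacing resolution by catalytic asymmetric C-C bond formation. Grignard reagent 3 and Zn(OMe)2 give, after removal of the precipitated magnesium salts, bis(2-methylprop-1-enyl)zinc F3. This is added to aldehyde 2 in toluene at 0 °C with catalytic (-)-MIB, an amino alcohol that directs alkyl and alkenyl transfer to the Si face of aromatic aldehydes. The addition should give the (S)-alcohol 5 directly.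

Step 8.
- What may go wrong: during the quench the liberated N,O-dimethylhydroxylamine, or excess acetylide, may add to the newly freed terminal ynone. The ynone may also polymerise in the concentrated crude mixture.
- Fallback: it sets out from 11 and comes back at 13 by a detour in oxidation state, so that no amine is present when the ynone appears. Reduction with i-Bu2AlH (THF, -78 °C) gives (E)-3-{(2R,3R)-3-(triethylsilyloxy)-2-[2-(triethylsilyloxy)propan-2-yl]-2,3-dihydro-1-benzofuran-5-yl}prop-2-enal F4. Addition of 12 (THF, 0 °C) gives (E)-1-{(2R,3R)-3-(triethylsilyloxy)-2-[2-(triethylsilyloxy)propan-2-yl]-2,3-dihydro-1-benzofuran-5-yl}pent-1-en-4-yn-3-ol F5 as both carbinol epimers. MnO2 (CH2Cl2, rt) oxidises this doubly activated alcohol to 13.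

**Further compounds**
F1 | step 12 | 1-[2,4-dihydroxy-3-(3-methylbut-2-enyl)phenyl]ethanone | CC(=O)c1ccc(O)c(CC=C(C)C)c1O
F2 | step 12 | (2R,3R)-3-(triethylsilyloxy)-2-[2-(triethylsilyloxy)propan-2-yl]-2,3-dihydro-1-benzofuran-5-carbaldehyde | O=Cc1ccc2c(c1)[C@@H](O[Si](CC)(CC)CC)[C@H](C(C)(C)O[Si](CC)(CC)CC)O2
F3 | step 3 | bis(2-methylprop-1-enyl)zinc | CC(C)=C[Zn]C=C(C)C
F4 | step 8 | (E)-3-{(2R,3R)-3-(triethylsilyloxy)-2-[2-(triethylsilyloxy)propan-2-yl]-2,3-dihydro-1-benzofuran-5-yl}prop-2-enal | O=C/C=C/c1ccc2c(c1)[C@@H](O[Si](CC)(CC)CC)[C@H](C(C)(C)O[Si](CC)(CC)CC)O2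
F5 | step 8 | (E)-1-{(2R,3R)-3-(triethylsilyloxy)-2-[2-(triethylsilyloxy)propan-2-yl]-2,3-dihydro-1-benzofuran-5-yl}pent-1-en-4-yn-3-ol (both carbinol epimers) | C#CC(O)/C=C/c1ccc2c(c1)[C@@H](O[Si](CC)(CC)CC)[C@H](C(C)(C)O[Si](CC)(CC)CC)O2
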